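**Retrosynthetic overview**

1. Locants used throughout: C1 is the lactone carbonyl, C2 its CH2, C3 the ring-fusion CH that carries the peroxide oxygen, C4 the ring-fusion carbon that carries CH3 and the lactone oxygen, C5 the ring CH2, C6 the peroxide carbon that carries CH3 and the 10-phenyldecyl chain (C7–C16).
2. The last disconnection is the lactone O–C4 bond; it and the peroxide O–C3 bond are made in one operation from the acyclic hydroperoxy β-lactone 18, the hydroperoxide opening the four-membered lactone at C3 and the freed acid closing onto C4.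
3. The enabling feature is that the γ-lactone is a ring-expanded β-lactone: C1 and the oxygen-bearing C3 are 1,3-related, so the carboxyl can be carried as a strained oxetan-2-one that is electrophile at C3 and masked nucleophile at once, and C4 is a fully substituted, methyl-bearing carbon γ to C1 that is reached as a tertiary cation from a C4 methylidene.
4. Stereocentres: C6 from (R)-linalool through oxetane perhydrolysis (inversion); C3 from a catalyst-controlled ketene–aldehyde cycloaddition followed by inversion in the key step; C4 from the cis ring fusion.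
5. Ring order: oxetane (temporary) → β-lactone (temporary) → 1,2-dioxane → γ-lactone; the chain comes from (8-bromooctyl)benzene by Wittig reaction and diimide reduction.

Key step: step 13

Assumption: commercial (R)-(−)-linalool of high enantiomeric purity is used; what remains of the minor enantiomer becomes a diastereomer once C3 is set in step 11 and should be removable by chromatography there.

**Route**

Step 1
Reactants: 1 (R)-(−)-linalool
Product: 3 (R)-3,7-dimethyloct-6-ene-1,3-diol, via alkylborane 2 (not isolated)
Conditions: 9-borabicyclo[3.3.1]nonane (9-BBN, 1.5 equiv), THF, 0 °C → rt; then NaOH aq., H2O2, 0 °C → rt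
Reagents that add atoms: hydrogen peroxide, OO
Why: The bulky dialkylborane adds anti-Markovnikov to the monosubstituted vinyl group much faster than to the trisubstituted alkene (hydroboration–oxidation), and the tertiary carbinol stereocentre is not touched.

Step 2
Reactants: 3 (R)-3,7-dimethyloct-6-ene-1,3-diol
Product: 5 (R)-2-methyl-2-(4-methylpent-3-en-1-yl)oxetane, via primary tosylate 4 (not isolated)
Conditions: n-BuLi (1.0 equiv), THF, 0 °C; TsCl (1.0 equiv), 0 °C → rt; then n-BuLi (1.0 equiv), 0 → 60 °C
Reagents that add atoms: none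
Why: Selective sulfonylation of the primary alkoxide and intramolecular Williamson etherification (4-exo-tet) by the tertiary alkoxide close the oxetane without breaking the C–O bond of the stereocentre, so its configuration is retained.

Step 3
Reactants: 5 (R)-2-methyl-2-(4-methylpent-3-en-1-yl)oxetane
Product: 6 (S)-3-hydroperoxy-3,7-dimethyloct-6-en-1-ol
Conditions: H2O2 (dried ethereal solution, 10 equiv), Me3SiOTf (0.2 equiv), Et2O, −78 → 0 °C
Reagents that add atoms: hydrogen peroxide, OO
Why: The activated oxetane is opened by hydrogen peroxide at its more substituted carbon in a strain-driven, SN2-like perhydrolysis that proceeds with inversion, turning the (R) tertiary ether carbon into the (S) tertiary hydroperoxide carbon that becomes C6.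

Step 4
Reactants: 6 (S)-3-hydroperoxy-3,7-dimethyloct-6-en-1-ol
Product: 7 (S)-3-[(2-methoxypropan-2-yl)peroxy]-3,7-dimethyloct-6-en-1-ol
Conditions: 2-methoxypropene (1.05 equiv), pyridinium p-toluenesulfonate (5 mol%), CH2Cl2, −20 °C
Reagents that add atoms: 2-methoxypropene, COC(C)=C
Why: Acid-catalysed addition of the hydroperoxide, the more acidic and more reactive O–H, to the enol ether (peroxyketal formation) should occur selectively at low temperature and masks the O–O–H against base and oxidants.

Step 5
Reactants: 7 (S)-3-[(2-methoxypropan-2-yl)peroxy]-3,7-dimethyloct-6-en-1-ol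
Product: 8 (S)-3-[(2-methoxypropan-2-yl)peroxy]-3,7-dimethyloct-6-enal
Conditions: Dess–Martin periodinane (1.3 equiv), pyridine, CH2Cl2, 0 °C → rt
Reagents that add atoms: none
Why: Dess–Martin oxidation under buffered, non-basic conditions stops at the aldehyde and leaves the peroxyketal, the alkene and the stereocentre intact.

Step 6
Reactants: 9 (8-bromooctyl)benzene
Product: 10 (8-phenyloctyl)triphenylphosphonium bromide
Conditions: PPh3 (1.05 equiv), MeCN, reflux
Reagents that add atoms: triphenylphosphine, c1ccc(cc1)P(c1ccccc1)c1ccccc1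
Why: SN2 quaternization of the phosphine by the primary bromide gives the Wittig salt.

Step 7
Reactants: 8 (S)-3-[(2-methoxypropan-2-yl)peroxy]-3,7-dimethyloct-6-enal; 10 (8-phenyloctyl)triphenylphosphonium bromide
Product: 12 {(8Z,11S)-11-[(2-methoxypropan-2-yl)peroxy]-11,15-dimethylhexadeca-8,14-dien-1-yl}benzene, via phosphonium ylide 11 (not isolated)
Conditions: 10, NaN(SiMe3)2 (1.0 equiv), THF, 0 °C; then 8, −78 °C → rt
Reagents that add atoms: none
Why: Wittig olefination with the non-stabilised ylide at low temperature should outrun β-elimination of the peroxide and forms the C8–C9 bond as the Z-alkene, whose geometry is irrelevant because it is reduced next.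

Step 8
Reactants: 12 {(8Z,11S)-11-[(2-methoxypropan-2-yl)peroxy]-11,15-dimethylhexadeca-8,14-dien-1-yl}benzene
Product: 13 {(11R)-11-[(2-methoxypropan-2-yl)peroxy]-11,15-dimethylhexadec-14-en-1-yl}benzene
Conditions: 2-nitrobenzenesulfonylhydrazide (3 equiv), Et3N, CH2Cl2, rt
Reagents that add atoms: none
Why: Diimide, generated from the sulfonylhydrazide, transfers H2 in a concerted syn fashion to the unhindered 1,2-disubstituted alkene far faster than to the trisubstituted one and does not cleave O–O bonds (diimide reduction); the descriptor changes only because the priorities change.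

Step 9
Reactants: 13 {(11R)-11-[(2-methoxypropan-2-yl)peroxy]-11,15-dimethylhexadec-14-en-1-yl}benzene
Product: 15 (R)-4-[(2-methoxypropan-2-yl)peroxy]-4-methyl-14-phenyltetradecanal, via ozonide 14 (not isolated)
Conditions: O3, CH2Cl2, −78 °C (stopped at the first persistent blue); then Me2S, −78 °C → rt
Reagents that add atoms: ozone, [O-][O+]=O
Why: Ozonolysis with reductive work-up cleaves the remaining trisubstituted alkene to the aldehyde, while the saturated peroxyketal and the arene are inert at −78 °C.

Step 10
Reactants: 15 (R)-4-[(2-methoxypropan-2-yl)peroxy]-4-methyl-14-phenyltetradecanal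
Product: 16 (R)-4-[(2-methoxypropan-2-yl)peroxy]-4-methyl-2-methylidene-14-phenyltetradecanal
Conditions: N,N-dimethylmethyleneiminium iodide (2 equiv), Et3N (3 equiv), CH2Cl2, rt
Reagents that add atoms: N,N-dimethylmethyleneiminium iodide, C=[N+](C)C.[I-]
Why: Mannich reaction of the aldehyde with the iminium salt and in situ β-elimination of dimethylamine (α-methylenation) install the methylidene that becomes the C4 methyl group.

Step 11
Reactants: 16 (R)-4-[(2-methoxypropan-2-yl)peroxy]-4-methyl-2-methylidene-14-phenyltetradecanal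
Product: 17 (R)-4-{(R)-4-[(2-methoxypropan-2-yl)peroxy]-4-methyl-14-phenyltetradec-1-en-2-yl}oxetan-2-one
Conditions: AcCl (3 equiv, slow addition), iPr2NEt, O-trimethylsilylquinine (15 mol%), LiClO4 (2 equiv), CH2Cl2/Et2O, −78 °C
Reagents that add atoms: acetyl chloride, CC(Cl)=O
Why: In this catalytic asymmetric ketene–aldehyde [2+2] cyclocondensation the alkaloid-bound acetyl ammonium enolate adds to the LiClO4-activated aldehyde and lactonizes, the alkaloid controlling the new C3 stereocentre; the quinine-derived catalyst is expected to give the (R)-lactone by analogy with the facial sense of the parent cinchona-catalysed cycloaddition, and its quinidine-derived pseudoenantiomer is at hand if the sense proves opposite.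

Step 12
Reactants: 17 (R)-4-{(R)-4-[(2-methoxypropan-2-yl)peroxy]-4-methyl-14-phenyltetradec-1-en-2-yl}oxetan-2-one
Product: 18 (R)-4-[(R)-4-hydroperoxy-4-methyl-14-phenyltetradec-1-en-2-yl]oxetan-2-one
Conditions: AcOH/THF/H2O (4:2:1), 0 °C → rt
Reagents that add atoms: none
Why: Mild aqueous acid hydrolyses the labile mixed peroxyketal to the free hydroperoxide, while the β-lactone and the 1,1-disubstituted alkene, which need a stronger acid or an anionic nucleophile, should survive.

Step 13
Reactants: 18 (R)-4-[(R)-4-hydroperoxy-4-methyl-14-phenyltetradec-1-en-2-yl]oxetan-2-one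
Product: 20 (3R,4aS,7aS)-3,4a-dimethyl-3-(10-phenyldecyl)tetrahydrofuro[3,2-c][1,2]dioxin-6(3H)-one (CNP0407146.3), via dioxane acid 19 (not isolated)
Conditions: KOtBu (1.0 equiv), 18-crown-6 (1.0 equiv), toluene, −20 → 0 °C; then CF3CO2H (excess), CH2Cl2, 0 °C → rt
Reagents that add atoms: none
Why: Proposed new method: deprotonation gives the tertiary peroxide anion, which attacks C3 of the β-lactone from the rear in a 6-exo-tet alkyl–oxygen cleavage (SN2, driven by release of the four-ring strain and by allylic activation), closing the 1,2-dioxane and unmasking carboxylate 19; acidification then protonates the methylidene terminus to the tertiary C4 cation, which the carboxyl oxygen captures in a Markovnikov 5-exo closure that forms the lactone O–C4 bond and the C4 methyl group. The closest known reaction types are the strain-driven 6-exo opening of oxetanes by tethered hydroperoxides with inversion, the base-mediated 6-exo-tet cyclization of hydroperoxy sulfonates, the SN2 alkyl–oxygen opening of 4-substituted β-lactones by soft anions such as azide, thiolate or carboxylate, and the acid-catalysed lactonization of 4-methylidene alkanoic acids. C3 is set by inversion of the catalyst-derived (R)-lactone centre to (S), and C6 is carried through unchanged. C4 is set by the two-atom tether, which can deliver the carboxyl oxygen only to the face of the cation syn to the CH2 arm, so that the cis-fused, angular-methyl lactone (also the less strained isomer) should result. The step needs SN2 attack at C3 in preference to acyl attack (which would require an eight-membered transition state) and to SN2′ attack at the methylidene terminus; the short chair-like tether and the poor SN2′ reactivity of oxygen anions without a metal are expected to secure this. It also needs the hydroperoxide to be consumed before any strong acid is present, because acid would otherwise drive Markovnikov 5-exo addition of the O–O–H to the alkene to give a 1,2-dioxolane; the base-then-acid order secures this.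

**Compound list**

1 | (R)-(−)-linalool | C=C[C@](C)(O)CCC=C(C)C | starting material
2 | (S)-1-(9-borabicyclo[3.3.1]nonan-9-yl)-3,7-dimethyloct-6-en-3-ol (alkylborane, not isolated) | CC(C)=CCC[C@@](C)(O)CCB1C2CCCC1CCC2 | intermediate
3 | (R)-3,7-dimethyloct-6-ene-1,3-diol | OCC[C@](C)(O)CCC=C(C)C | intermediate
4 | (R)-3-hydroxy-3,7-dimethyloct-6-en-1-yl 4-methylbenzenesulfonate (present as its lithium alkoxide, not isolated) | Cc1ccc(cc1)S(=O)(=O)OCC[C@](C)(O)CCC=C(C)C | intermediate
5 | (R)-2-methyl-2-(4-methylpent-3-en-1-yl)oxetane | C1C[C@](C)(O1)CCC=C(C)C | intermediate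
6 | (S)-3-hydroperoxy-3,7-dimethyloct-6-en-1-ol | OCC[C@@](C)(OO)CCC=C(C)C | intermediate
7 | (S)-3-[(2-methoxypropan-2-yl)peroxy]-3,7-dimethyloct-6-en-1-ol | OCC[C@@](C)(OOC(C)(C)OC)CCC=C(C)C | intermediate
8 | (S)-3-[(2-methoxypropan-2-yl)peroxy]-3,7-dimethyloct-6-enal | O=CC[C@@](C)(OOC(C)(C)OC)CCC=C(C)C | intermediate
9 | (8-bromooctyl)benzene | BrCCCCCCCCc1ccccc1 | starting material
10 | (8-phenyloctyl)triphenylphosphonium bromide | [Br-].c1ccc(cc1)[P+](CCCCCCCCc1ccccc1)(c1ccccc1)c1ccccc1 | intermediate
11 | triphenyl(8-phenyloctylidene)phosphorane (ylide, not isolated) | c1ccc(cc1)P(=CCCCCCCCc1ccccc1)(c1ccccc1)c1ccccc1 | intermediate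
12 | {(8Z,11S)-11-[(2-methoxypropan-2-yl)peroxy]-11,15-dimethylhexadeca-8,14-dien-1-yl}benzene | c1ccccc1CCCCCCC/C=C\C[C@@](C)(OOC(C)(C)OC)CCC=C(C)C | intermediate
13 | {(11R)-11-[(2-methoxypropan-2-yl)peroxy]-11,15-dimethylhexadec-14-en-1-yl}benzene | c1ccccc1CCCCCCCCCC[C@@](C)(OOC(C)(C)OC)CCC=C(C)C | intermediate
14 | 3-{(3R)-3-[(2-methoxypropan-2-yl)peroxy]-3-methyl-13-phenyltridecyl}-5,5-dimethyl-1,2,4-trioxolane (ozonide, both configurations at the ring CH, not isolated) | c1ccccc1CCCCCCCCCC[C@@](C)(OOC(C)(C)OC)CCC1OOC(C)(C)O1 | intermediate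
15 | (R)-4-[(2-methoxypropan-2-yl)peroxy]-4-methyl-14-phenyltetradecanal | c1ccccc1CCCCCCCCCC[C@@](C)(OOC(C)(C)OC)CCC=O | intermediate
16 | (R)-4-[(2-methoxypropan-2-yl)peroxy]-4-methyl-2-methylidene-14-phenyltetradecanal | c1ccccc1CCCCCCCCCC[C@@](C)(OOC(C)(C)OC)CC(=C)C=O | intermediate
17 | (R)-4-{(R)-4-[(2-methoxypropan-2-yl)peroxy]-4-methyl-14-phenyltetradec-1-en-2-yl}oxetan-2-one | c1ccccc1CCCCCCCCCC[C@@](C)(OOC(C)(C)OC)CC(=C)[C@H]1CC(=O)O1 | intermediate
18 | (R)-4-[(R)-4-hydroperoxy-4-methyl-14-phenyltetradec-1-en-2-yl]oxetan-2-one | c1ccccc1CCCCCCCCCC[C@@](C)(OO)CC(=C)[C@H]1CC(=O)O1 | intermediate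
19 | 2-[(3S,6R)-6-methyl-4-methylidene-6-(10-phenyldecyl)-1,2-dioxan-3-yl]acetic acid (present as its potassium salt, not isolated) | C[C@@]1(CCCCCCCCCCc2ccccc2)CC(=C)[C@H](CC(=O)O)OO1 | intermediate
20 | (3R,4aS,7aS)-3,4a-dimethyl-3-(10-phenyldecyl)tetrahydrofuro[3,2-c][1,2]dioxin-6(3H)-one, cis-fused (CNP0407146.3) | C[C@@]1(CCCCCCCCCCc2ccccc2)C[C@]2(C)OC(=O)C[C@@H]2OO1 | target

**Step count and risks**

Total step count: 13. Longest linear sequence: 12 steps (steps 1–5 and 7–13, from linalool).

Steps most likely to fail:

1. Step 13 (Proposed new method). The peroxide anion may attack the lactone carbonyl (acyl–oxygen cleavage and oligomeric peresters) or the methylidene terminus (SN2′). The new allylic peroxide may also fragment under base (Kornblum–DeLaMare), or the acid stage may ionize a C–O bond of the peroxide. The fallback sets out from 17 and uses known reaction types, with the two ring closures separated. Reduction of the β-lactone with LiBH4 (THF, 0 °C) gives (3R,6R)-6-[(2-methoxypropan-2-yl)peroxy]-6-methyl-4-methylidene-16-phenylhexadecane-1,3-diol F1. Selective sulfonylation of the primary hydroxyl (TsCl, pyridine, 0 °C) gives (3R,6R)-3-hydroxy-6-[(2-methoxypropan-2-yl)peroxy]-6-methyl-4-methylidene-16-phenylhexadecyl 4-methylbenzenesulfonate F2. KOtBu (THF, 0 °C) closes this, with retention at C3, to (R)-2-{(R)-4-[(2-methoxypropan-2-yl)peroxy]-4-methyl-14-phenyltetradec-1-en-2-yl}oxetane F3. Aqueous AcOH removes the peroxyketal to give (R)-2-[(R)-4-hydroperoxy-4-methyl-14-phenyltetradec-1-en-2-yl]oxetane F4. Me3SiOTf (catalytic, buffered with 2,6-di-tert-butyl-4-methylpyridine, CH2Cl2, −78 °C) then promotes the 6-exo opening of the oxetane by the tethered hydroperoxide with inversion at C3, giving 2-[(3S,6R)-6-methyl-4-methylidene-6-(10-phenyldecyl)-1,2-dioxan-3-yl]ethan-1-ol F5. Oxidation with catalytic 2,2,6,6-tetramethylpiperidin-1-oxyl and PhI(OAc)2 in wet MeCN returns to the route at acid 19, which is lactonized with CF3CO2H as in the second stage of step 13 to give 20.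

2. Step 11. The conjugated, α-branched enal may react too slowly with the ammonium enolate, so that ketene dimerization takes over, or facial control may be insufficient. The fallback sets out from 16 and uses a base-mediated chiral acetate aldol followed by a retentive lactonization. The dianion of (R)-2-hydroxy-1,2,2-triphenylethyl acetate (LiN(iPr)2, THF, −78 °C; MgBr2) is added to 16 at −110 °C to give (R)-2-hydroxy-1,2,2-triphenylethyl (3R,6R)-3-hydroxy-6-[(2-methoxypropan-2-yl)peroxy]-6-methyl-4-methylidene-16-phenylhexadecanoate F6. KOH in MeOH/H2O liberates (3R,6R)-3-hydroxy-6-[(2-methoxypropan-2-yl)peroxy]-6-methyl-4-methylidene-16-phenylhexadecanoic acid F7, and carboxyl activation with PhSO2Cl in pyridine (0 °C) closes the β-lactone with retention at C3, returning to the route at 17.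

3. Step 7. The β-peroxy aldehyde may lose its peroxide by base-induced β-elimination before or instead of olefination. The fallback sets out from alcohol 7 and avoids the carbonyl. (CF3SO2)2O and 2,6-lutidine (CH2Cl2, −78 °C) give (S)-3-[(2-methoxypropan-2-yl)peroxy]-3,7-dimethyloct-6-en-1-yl trifluoromethanesulfonate F8. This is alkylated (THF/DMPU, −78 → −20 °C) with the lithium acetylide (n-BuLi) of 8-phenyloct-1-yne F9, itself made from commercial (6-bromohexyl)benzene and LiC≡CH·H2NCH2CH2NH2 in DMSO, to give {(11S)-11-[(2-methoxypropan-2-yl)peroxy]-11,15-dimethylhexadec-14-en-7-yn-1-yl}benzene F10. Exhaustive diimide reduction of the alkyne under the conditions of step 8, with a larger excess of the hydrazide, returns to the route at 13.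

Further compounds
F1 | step 13 | (3R,6R)-6-[(2-methoxypropan-2-yl)peroxy]-6-methyl-4-methylidene-16-phenylhexadecane-1,3-diol | c1ccccc1CCCCCCCCCC[C@@](C)(OOC(C)(C)OC)CC(=C)[C@H](O)CCO
F2 | step 13 | (3R,6R)-3-hydroxy-6-[(2-methoxypropan-2-yl)peroxy]-6-methyl-4-methylidene-16-phenylhexadecyl 4-methylbenzenesulfonate | c1ccccc1CCCCCCCCCC[C@@](C)(OOC(C)(C)OC)CC(=C)[C@H](O)CCOS(=O)(=O)c1ccc(C)cc1
F3 | step 13 | (R)-2-{(R)-4-[(2-methoxypropan-2-yl)peroxy]-4-methyl-14-phenyltetradec-1-en-2-yl}oxetane | c1ccccc1CCCCCCCCCC[C@@](C)(OOC(C)(C)OC)CC(=C)[C@H]1CCO1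
F4 | step 13 | (R)-2-[(R)-4-hydroperoxy-4-methyl-14-phenyltetradec-1-en-2-yl]oxetane | c1ccccc1CCCCCCCCCC[C@@](C)(OO)CC(=C)[C@H]1CCO1
F5 | step 13 | 2-[(3S,6R)-6-methyl-4-methylidene-6-(10-phenyldecyl)-1,2-dioxan-3-yl]ethan-1-ol | C[C@@]1(CCCCCCCCCCc2ccccc2)CC(=C)[C@H](CCO)OO1
F6 | step 11 | (R)-2-hydroxy-1,2,2-triphenylethyl (3R,6R)-3-hydroxy-6-[(2-methoxypropan-2-yl)peroxy]-6-methyl-4-methylidene-16-phenylhexadecanoate | c1ccccc1CCCCCCCCCC[C@@](C)(OOC(C)(C)OC)CC(=C)[C@H](O)CC(=O)O[C@H](c1ccccc1)C(O)(c1ccccc1)c1ccccc1
F7 | step 11 | (3R,6R)-3-hydroxy-6-[(2-methoxypropan-2-yl)peroxy]-6-methyl-4-methylidene-16-phenylhexadecanoic acid | c1ccccc1CCCCCCCCCC[C@@](C)(OOC(C)(C)OC)CC(=C)[C@H](O)CC(=O)O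
F8 | step 7 | (S)-3-[(2-methoxypropan-2-yl)peroxy]-3,7-dimethyloct-6-en-1-yl trifluoromethanesulfonate | FC(F)(F)S(=O)(=O)OCC[C@@](C)(OOC(C)(C)OC)CCC=C(C)C
F9 | step 7 | 8-phenyloct-1-yne | C#CCCCCCCc1ccccc1
F10 | step 7 | {(11S)-11-[(2-methoxypropan-2-yl)peroxy]-11,15-dimethylhexadec-14-en-7-yn-1-yl}benzene | c1ccccc1CCCCCCC#CCC[C@@](C)(OOC(C)(C)OC)CCC=C(C)C
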